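**Strategy.** The route rests on closing the cyclohexane by joining its side-chain-bearing CH (C-2) to the quaternary CMe2 carbon (C-3). This exploits the 1,2-relationship between C-2 and the carboxyl-bearing C-1 of the cyclohexane: C-2 is the β-carbon of an acrylate. A hydrogen-atom-transfer-initiated Giese cyclisation of an (E)-α-alkylidene-γ-butyrolactone carrying an isobutenyl group forms this bond, the quaternary carbon and both ring stereocentres in one operation. The lactone is a temporary bridge that relays one CBS-derived carbinol centre and is removed afterwards. The precursor is joined by Horner–Wadsworth–Emmons olefination from a lactone phosphonate and a chromane aldehyde made from (R)-linalool.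

Key step: step 9

Remark: the carbinol C–O bond of (R)-linalool is never broken, so it becomes C-2 of the chromene with unchanged spatial arrangement; where its descriptor changes in intermediates (5, 8, 9), only the CIP priorities have changed.

Step 1
Reactants: 1 1-bromo-3-methoxy-5-methylbenzene
Product: 3 1-bromo-2-iodo-3-methoxy-5-methylbenzene, via aryllithium 2 (not isolated)
Conditions: LiN(iPr)2 (1.1 equiv), THF, −78 °C; then I2, −78 °C to rt
Reagents that add atoms: iodine, [I][I]
Why: Directed ortho-lithiation removes the proton flanked by bromine and methoxy, the most acidic one, and iodine traps the aryllithium at low temperature before benzyne formation can set in.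

Step 2
Reactants: 4 (R)-linalool; 3 1-bromo-2-iodo-3-methoxy-5-methylbenzene
Product: 6 (3R)-1-(2-bromo-6-methoxy-4-methylphenyl)-3,7-dimethyloct-6-en-3-ol, via alkylborane 5 (not isolated)
Conditions: 9-BBN (2.2 equiv), THF, 0 °C to rt; then 3, PdCl2(dppf) (5 mol %), AsPh3, Cs2CO3, DMF/H2O, 50 °C
Reagents that add atoms: none
Why: 9-BBN hydroborates only the monosubstituted vinyl group, and the B-alkyl Suzuki–Miyaura coupling should take place at the C–I bond in preference to the C–Br bond, with the carbinol stereocentre untouched.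

Step 3
Reactants: 6 (3R)-1-(2-bromo-6-methoxy-4-methylphenyl)-3,7-dimethyloct-6-en-3-ol
Product: 7 (2R)-5-methoxy-2,7-dimethyl-2-(4-methylpent-3-en-1-yl)-3,4-dihydro-2H-chromene
Conditions: Pd(OAc)2 (5 mol %), 2-(di-tert-butylphosphino)-1,1'-binaphthyl (6 mol %), Cs2CO3, toluene, 80 °C
Reagents that add atoms: none
Why: Intramolecular palladium-catalysed C–O coupling (Buchwald–Hartwig etherification) of the tertiary alcohol with the aryl bromide closes the six-membered ether ring without breaking any bond at the stereocentre, so its configuration is retained.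

Step 4
Reactants: 7 (2R)-5-methoxy-2,7-dimethyl-2-(4-methylpent-3-en-1-yl)-3,4-dihydro-2H-chromene
Product: 9 3-[(2S)-5-methoxy-2,7-dimethyl-3,4-dihydro-2H-chromen-2-yl]propanal, via diol 8 (not isolated)
Conditions: OsO4 (2 mol %), NaIO4 (4 equiv), 2,6-lutidine, 1,4-dioxane/H2O (3:1), rt
Reagents that add atoms: osmium tetroxide, O=[Os](=O)(=O)=O; sodium periodate, [Na+].[O-]I(=O)(=O)=O
Why: Lemieux–Johnson oxidation, in which osmylation of the only alkene (electron-rich, trisubstituted) and periodate cleavage of the diol give the aldehyde while the arene stays inert.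

Step 5
Reactants: 10 methyl 4-chloro-4-oxobutanoate; 11 (2-methylprop-1-en-1-yl)magnesium bromide
Product: 12 methyl 6-methyl-4-oxohept-5-enoate
Conditions: Fe(acac)3 (3 mol %), THF, −78 °C
Reagents that add atoms: none
Why: Iron-catalysed acylation of the alkenyl Grignard reagent by the acid chloride (Kumada-type cross-coupling) should be much faster than its addition to the ester or to the enone formed.

Step 6
Reactants: 12 methyl 6-methyl-4-oxohept-5-enoate
Product: 14 (5R)-5-(2-methylprop-1-en-1-yl)oxolan-2-one, via hydroxy ester 13 (not isolated)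
Conditions: (S)-2-methyl-CBS-oxazaborolidine (10 mol %), catecholborane, toluene, −78 °C; MeOH quench; then PPTS (cat.), toluene, 50 °C
Reagents that add atoms: none
Why: Corey–Bakshi–Shibata reduction in which the alkenyl group acts as the large substituent, so the (S)-catalyst should give the (4R)-alcohol, which lactonises under acid too mild to ionise the allylic C–O bond.

Step 7
Reactants: 14 (5R)-5-(2-methylprop-1-en-1-yl)oxolan-2-one
Product: 16 diethyl [(5R)-5-(2-methylprop-1-en-1-yl)-2-oxooxolan-3-yl]phosphonate (both C-3 epimers), via enol phosphate 15 (not isolated)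
Conditions: LiN(iPr)2 (2.2 equiv), THF, −78 °C; ClP(O)(OEt)2; −78 °C to rt; aq. NH4Cl
Reagents that add atoms: diethyl chlorophosphate, CCOP(=O)(Cl)OCC
Why: Vinyl phosphate–phosphonate rearrangement, in which the lactone enolate is O-phosphorylated and the second equivalent of base induces the 1,3-shift of phosphorus from oxygen to carbon, remote from the C-5 stereocentre.

Step 8
Reactants: 16 diethyl [(5R)-5-(2-methylprop-1-en-1-yl)-2-oxooxolan-3-yl]phosphonate; 9 3-[(2S)-5-methoxy-2,7-dimethyl-3,4-dihydro-2H-chromen-2-yl]propanal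
Product: 17 (3E,5R)-3-{3-[(2R)-5-methoxy-2,7-dimethyl-3,4-dihydro-2H-chromen-2-yl]propylidene}-5-(2-methylprop-1-en-1-yl)oxolan-2-one
Conditions: NaH, THF, 0 °C to rt; chromatography to remove the minor Z isomer
Reagents that add atoms: none
Why: Horner–Wadsworth–Emmons olefination of an α-phosphono-γ-butyrolactone with an aliphatic aldehyde should give mainly the E-alkylidene lactone (side chain cis to the ring CH2), from which the Z isomer is separated.

Step 9
Reactants: 17 (3E,5R)-3-{3-[(2R)-5-methoxy-2,7-dimethyl-3,4-dihydro-2H-chromen-2-yl]propylidene}-5-(2-methylprop-1-en-1-yl)oxolan-2-one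
Product: 18 (1S,2R,5R)-2-{2-[(2R)-5-methoxy-2,7-dimethyl-3,4-dihydro-2H-chromen-2-yl]ethyl}-3,3-dimethyl-6-oxabicyclo[3.2.1]octan-7-one
Conditions: Fe(acac)3 (0.3 equiv), PhSiH3 (3 equiv, syringe pump), EtOH/(CH2OH)2 (5:1), 60 °C, 5 mM
Reagents that add atoms: none
Why: Hydrogen-atom transfer from the iron hydride (from Fe(acac)3 and PhSiH3) to the CH terminus of the isobutenyl group gives the tertiary CMe2 radical, which adds to the β-carbon of the alkylidene lactone (Giese addition); the bridgehead α-acyl radical is then quenched by hydrogen transfer. The closest known reaction is the iron-mediated reductive olefin coupling (HAT-initiated Giese reaction) in its intramolecular form. The cyclohexane closes 6-endo-trig with respect to the acceptor double bond; the 5-exo mode would attack the α-carbon and build a bicyclo[2.2.1] skeleton with two adjacent quaternary carbons, so it should not compete. The CH2–CMe2 arm on the (5R) lactone carbon can reach only one face of the exocyclic double bond, so with the E geometry the side chain ends anti to the lactone bridge: C-2 is set as R by the lactone stereocentre plus the alkene geometry, and the bridgehead C-1 as S by the bridge itself, which is the trans relationship of the target. The step needs hydrogen-atom transfer to the electron-rich trisubstituted alkene and not to the electron-poor alkylidene lactone, which the polarity of the metal hydride secures, and ring closure faster than reduction of the tertiary radical, which the nucleophilic-radical/electrophilic-acceptor pairing, high dilution and slow silane addition should favour.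

Step 10
Reactants: 18 (1S,2R,5R)-2-{2-[(2R)-5-methoxy-2,7-dimethyl-3,4-dihydro-2H-chromen-2-yl]ethyl}-3,3-dimethyl-6-oxabicyclo[3.2.1]octan-7-one
Product: 19 methyl (1S,2R,5R)-5-hydroxy-2-{2-[(2R)-5-methoxy-2,7-dimethyl-3,4-dihydro-2H-chromen-2-yl]ethyl}-3,3-dimethylcyclohexane-1-carboxylate
Conditions: NaOMe (0.2 equiv), MeOH, rt
Reagents that add atoms: methanol, CO
Why: Base-catalysed transesterification opens the strained bridged lactone to the hydroxy ester in which ester, side chain and hydroxyl are all equatorial, so C-1 has no driving force to epimerise.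

Step 11
Reactants: 19 methyl (1S,2R,5R)-5-hydroxy-2-{2-[(2R)-5-methoxy-2,7-dimethyl-3,4-dihydro-2H-chromen-2-yl]ethyl}-3,3-dimethylcyclohexane-1-carboxylate
Product: 20 methyl (1S,2R,5R)-5-[(1H-imidazol-1-ylcarbonothioyl)oxy]-2-{2-[(2R)-5-methoxy-2,7-dimethyl-3,4-dihydro-2H-chromen-2-yl]ethyl}-3,3-dimethylcyclohexane-1-carboxylate
Conditions: 1,1'-thiocarbonyldiimidazole, DMAP (cat.), ClCH2CH2Cl, 70 °C
Reagents that add atoms: 1,1'-thiocarbonyldiimidazole, S=C(n1ccnc1)n1ccnc1
Why: Acylation of the unhindered equatorial secondary alcohol under neutral conditions gives the thiocarbonyl derivative needed for Barton–McCombie deoxygenation.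

Step 12
Reactants: 20 methyl (1S,2R,5R)-5-[(1H-imidazol-1-ylcarbonothioyl)oxy]-2-{2-[(2R)-5-methoxy-2,7-dimethyl-3,4-dihydro-2H-chromen-2-yl]ethyl}-3,3-dimethylcyclohexane-1-carboxylate
Product: 21 methyl (1S,2R)-2-{2-[(2R)-5-methoxy-2,7-dimethyl-3,4-dihydro-2H-chromen-2-yl]ethyl}-3,3-dimethylcyclohexane-1-carboxylate
Conditions: Bu3SnH, AIBN (cat.), toluene, 110 °C
Reagents that add atoms: none
Why: Barton–McCombie deoxygenation, in which stannyl radical addition to C=S and β-scission give a secondary cyclohexyl radical that takes hydrogen from Bu3SnH, removes the temporary oxygen without touching C-1 or C-2.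

Step 13
Reactants: 21 methyl (1S,2R)-2-{2-[(2R)-5-methoxy-2,7-dimethyl-3,4-dihydro-2H-chromen-2-yl]ethyl}-3,3-dimethylcyclohexane-1-carboxylate
Product: 22 methyl (1S,2R)-2-{2-[(2R)-5-methoxy-2,7-dimethyl-2H-chromen-2-yl]ethyl}-3,3-dimethylcyclohexane-1-carboxylate
Conditions: DDQ (1.3 equiv), 1,4-dioxane, 100 °C
Reagents that add atoms: none
Why: DDQ dehydrogenation, by hydride abstraction from benzylic C-4 (cation stabilised by the ortho ring oxygen and ortho methoxy group) and proton loss from C-3, should give the 2H-chromene, the quaternary C-2 blocking further oxidation.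

Step 14
Reactants: 22 methyl (1S,2R)-2-{2-[(2R)-5-methoxy-2,7-dimethyl-2H-chromen-2-yl]ethyl}-3,3-dimethylcyclohexane-1-carboxylate
Product: 23 (1S,2R)-2-{2-[(2R)-5-hydroxy-2,7-dimethyl-2H-chromen-2-yl]ethyl}-3,3-dimethylcyclohexane-1-carboxylic acid
Conditions: NaSEt (6 equiv), DMF, 130 °C; then aq. HCl to pH 3
Reagents that add atoms: none
Why: Thiolate SN2 demethylation cleaves both the methyl ester and the aryl methyl ether in one non-acidic operation that should leave the chromene double bond and all three stereocentres untouched.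

**Compound list**

1 | 1-bromo-3-methoxy-5-methylbenzene | COc1cc(C)cc(Br)c1 | starting material
2 | (2-bromo-6-methoxy-4-methylphenyl)lithium | COc1cc(C)cc(Br)c1[Li] | intermediate
3 | 1-bromo-2-iodo-3-methoxy-5-methylbenzene | COc1cc(C)cc(Br)c1I | intermediate
4 | (R)-linalool, (3R)-3,7-dimethylocta-1,6-dien-3-ol | C=C[C@](C)(O)CCC=C(C)C | starting material
5 | 9-[(3S)-3-hydroxy-3,7-dimethyloct-6-en-1-yl]-9-borabicyclo[3.3.1]nonane | CC(C)=CCC[C@@](C)(O)CCB1C2CCCC1CCC2 | intermediate
6 | (3R)-1-(2-bromo-6-methoxy-4-methylphenyl)-3,7-dimethyloct-6-en-3-ol | COc1cc(C)cc(Br)c1CC[C@](C)(O)CCC=C(C)C | intermediate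
7 | (2R)-5-methoxy-2,7-dimethyl-2-(4-methylpent-3-en-1-yl)-3,4-dihydro-2H-chromene | COc1cc(C)cc2O[C@](C)(CCC=C(C)C)CCc12 | intermediate
8 | 5-[(2S)-5-methoxy-2,7-dimethyl-3,4-dihydro-2H-chromen-2-yl]-2-methylpentane-2,3-diol (both C-3 epimers) | COc1cc(C)cc2O[C@](C)(CCC(O)C(C)(C)O)CCc12 | intermediate
9 | 3-[(2S)-5-methoxy-2,7-dimethyl-3,4-dihydro-2H-chromen-2-yl]propanal | COc1cc(C)cc2O[C@](C)(CCC=O)CCc12 | intermediate
10 | methyl 4-chloro-4-oxobutanoate | COC(=O)CCC(Cl)=O | starting material
11 | (2-methylprop-1-en-1-yl)magnesium bromide | CC(C)=C[Mg]Br | starting material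
12 | methyl 6-methyl-4-oxohept-5-enoate | COC(=O)CCC(=O)C=C(C)C | intermediate
13 | methyl (4R)-4-hydroxy-6-methylhept-5-enoate | COC(=O)CC[C@@H](O)C=C(C)C | intermediate
14 | (5R)-5-(2-methylprop-1-en-1-yl)oxolan-2-one | O=C1CC[C@H](C=C(C)C)O1 | intermediate
15 | diethyl (5R)-5-(2-methylprop-1-en-1-yl)-4,5-dihydrofuran-2-yl phosphate | CCOP(=O)(OCC)OC1=CC[C@H](C=C(C)C)O1 | intermediate
16 | diethyl [(5R)-5-(2-methylprop-1-en-1-yl)-2-oxooxolan-3-yl]phosphonate (both C-3 epimers) | CCOP(=O)(OCC)C1C[C@H](C=C(C)C)OC1=O | intermediate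
17 | (3E,5R)-3-{3-[(2R)-5-methoxy-2,7-dimethyl-3,4-dihydro-2H-chromen-2-yl]propylidene}-5-(2-methylprop-1-en-1-yl)oxolan-2-one | COc1cc(C)cc2O[C@](C)(CC/C=C3\C[C@H](C=C(C)C)OC3=O)CCc12 | intermediate
18 | (1S,2R,5R)-2-{2-[(2R)-5-methoxy-2,7-dimethyl-3,4-dihydro-2H-chromen-2-yl]ethyl}-3,3-dimethyl-6-oxabicyclo[3.2.1]octan-7-one | COc1cc(C)cc2O[C@](C)(CC[C@@H]3[C@@H]4C[C@H](CC3(C)C)OC4=O)CCc12 | intermediate
19 | methyl (1S,2R,5R)-5-hydroxy-2-{2-[(2R)-5-methoxy-2,7-dimethyl-3,4-dihydro-2H-chromen-2-yl]ethyl}-3,3-dimethylcyclohexane-1-carboxylate | COc1cc(C)cc2O[C@](C)(CC[C@@H]3[C@@H](C(=O)OC)C[C@@H](O)CC3(C)C)CCc12 | intermediate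
20 | methyl (1S,2R,5R)-5-[(1H-imidazol-1-ylcarbonothioyl)oxy]-2-{2-[(2R)-5-methoxy-2,7-dimethyl-3,4-dihydro-2H-chromen-2-yl]ethyl}-3,3-dimethylcyclohexane-1-carboxylate | COc1cc(C)cc2O[C@](C)(CC[C@@H]3[C@@H](C(=O)OC)C[C@@H](OC(=S)n4ccnc4)CC3(C)C)CCc12 | intermediate
21 | methyl (1S,2R)-2-{2-[(2R)-5-methoxy-2,7-dimethyl-3,4-dihydro-2H-chromen-2-yl]ethyl}-3,3-dimethylcyclohexane-1-carboxylate | COc1cc(C)cc2O[C@](C)(CC[C@@H]3[C@@H](C(=O)OC)CCCC3(C)C)CCc12 | intermediate
22 | methyl (1S,2R)-2-{2-[(2R)-5-methoxy-2,7-dimethyl-2H-chromen-2-yl]ethyl}-3,3-dimethylcyclohexane-1-carboxylate | COc1cc(C)cc2O[C@](C)(CC[C@@H]3[C@@H](C(=O)OC)CCCC3(C)C)C=Cc12 | intermediate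
23 | (1S,2R)-2-{2-[(2R)-5-hydroxy-2,7-dimethyl-2H-chromen-2-yl]ethyl}-3,3-dimethylcyclohexane-1-carboxylic acid | Cc1cc(O)c2c(c1)O[C@](C)(CC[C@@H]1[C@@H](C(=O)O)CCCC1(C)C)C=C2 | target

**Totals.** Total step count: 14. Longest linear sequence: 11 steps (steps 1, 2, 3, 4, 8, 9, 10, 11, 12, 13, 14).

**Steps most likely to fail**

Step 9 (key step). Ring closure has to build a strained bridged lactone and may be slower than reduction of the tertiary radical, so that the isobutenyl group is merely hydrogenated. The fallback dispenses with the temporary ring; it sets out from keto ester 12 and aldehyde 9 and comes back at ester 21. Reduction of 12 with the (R)-CBS catalyst gives the (4S)-hydroxy ester F1, which is silylated at once (TBSCl, imidazole) to the silyl ether F2. α-Phosphorylation as in step 7 gives the phosphonate F3, and Horner–Wadsworth–Emmons reaction with 9 gives the open-chain (E)-enoate F4 after removal of the Z isomer. Under the conditions of step 9, F4 should undergo an unstrained 6-endo Giese cyclisation through a chair. In that chair the silyloxy group stays equatorial to avoid a 1,3-diaxial contact with the axial methyl of the attacking CMe2 carbon, and the E geometry then places the side chain cis to it, giving the cyclohexane silyl ether F5 with the same (2R) centre (C-1 epimers). TBAF gives the alcohol F6, thiocarbonyldiimidazole the imidazolide F7, and Bu3SnH a mixture of 21 and its C-1 epimer F8. NaOMe in MeOH equilibrates this towards the diequatorial trans ester 21, which is separated; the cis ester is recycled.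

Step 8. Control of the double-bond geometry may be poor, and the geometry is translated directly into the configuration at ring C-2. The fallback sets out from lactone 14 and aldehyde 9 and comes back at 17. Aldol addition of the lithium enolate of 14 (LiN(iPr)2, THF, −78 °C) to 9 gives the β-hydroxy lactone F9 as a diastereomer mixture, and mesylation (MsCl, Et3N) gives the mesylate F10. DBU-induced E1cB elimination with equilibration should then give the more stable E-alkylidene lactone 17.

Step 13. Hydride abstraction may be incomplete, or the aryl methyl group may be oxidised in competition. The fallback sets out from 21 and comes back at 22 by the stepwise chromanone route. Benzylic oxygenation at C-4 (CrO3, 3,5-dimethylpyrazole, CH2Cl2, −20 °C) gives the chroman-4-one F11, NaBH4 reduces it to the chroman-4-ol F12, and acid-catalysed dehydration (TsOH, benzene, 80 °C) gives chromene 22.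

**Further compounds**

F1 | step 9 | methyl (4S)-4-hydroxy-6-methylhept-5-enoate | COC(=O)CC[C@H](O)C=C(C)C
F2 | step 9 | methyl (4S)-4-[(tert-butyldimethylsilyl)oxy]-6-methylhept-5-enoate | COC(=O)CC[C@H](O[Si](C)(C)C(C)(C)C)C=C(C)C
F3 | step 9 | methyl (4S)-4-[(tert-butyldimethylsilyl)oxy]-2-(diethoxyphosphoryl)-6-methylhept-5-enoate (both C-2 epimers) | CCOP(=O)(OCC)C(C[C@H](O[Si](C)(C)C(C)(C)C)C=C(C)C)C(=O)OC
F4 | step 9 | methyl (2E)-2-{(2S)-2-[(tert-butyldimethylsilyl)oxy]-4-methylpent-3-en-1-yl}-5-[(2R)-5-methoxy-2,7-dimethyl-3,4-dihydro-2H-chromen-2-yl]pent-2-enoate | COc1cc(C)cc2O[C@](C)(CC/C=C(\C[C@H](O[Si](C)(C)C(C)(C)C)C=C(C)C)C(=O)OC)CCc12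
F5 | step 9 | methyl (2R,5S)-5-[(tert-butyldimethylsilyl)oxy]-2-{2-[(2R)-5-methoxy-2,7-dimethyl-3,4-dihydro-2H-chromen-2-yl]ethyl}-3,3-dimethylcyclohexane-1-carboxylate (both C-1 epimers) | COc1cc(C)cc2O[C@](C)(CC[C@@H]3C(C(=O)OC)C[C@H](O[Si](C)(C)C(C)(C)C)CC3(C)C)CCc12
F6 | step 9 | methyl (2R,5S)-5-hydroxy-2-{2-[(2R)-5-methoxy-2,7-dimethyl-3,4-dihydro-2H-chromen-2-yl]ethyl}-3,3-dimethylcyclohexane-1-carboxylate (both C-1 epimers) | COc1cc(C)cc2O[C@](C)(CC[C@@H]3C(C(=O)OC)C[C@H](O)CC3(C)C)CCc12
F7 | step 9 | methyl (2R,5S)-5-[(1H-imidazol-1-ylcarbonothioyl)oxy]-2-{2-[(2R)-5-methoxy-2,7-dimethyl-3,4-dihydro-2H-chromen-2-yl]ethyl}-3,3-dimethylcyclohexane-1-carboxylate (both C-1 epimers) | COc1cc(C)cc2O[C@](C)(CC[C@@H]3C(C(=O)OC)C[C@H](OC(=S)n4ccnc4)CC3(C)C)CCc12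
F8 | step 9 | methyl (1R,2R)-2-{2-[(2R)-5-methoxy-2,7-dimethyl-3,4-dihydro-2H-chromen-2-yl]ethyl}-3,3-dimethylcyclohexane-1-carboxylate | COc1cc(C)cc2O[C@](C)(CC[C@@H]3[C@H](C(=O)OC)CCCC3(C)C)CCc12
F9 | step 8 | (5R)-3-{1-hydroxy-3-[(2S)-5-methoxy-2,7-dimethyl-3,4-dihydro-2H-chromen-2-yl]propyl}-5-(2-methylprop-1-en-1-yl)oxolan-2-one (diastereomer mixture) | COc1cc(C)cc2O[C@](C)(CCC(O)C3C[C@H](C=C(C)C)OC3=O)CCc12
F10 | step 8 | 3-[(2S)-5-methoxy-2,7-dimethyl-3,4-dihydro-2H-chromen-2-yl]-1-[(5R)-5-(2-methylprop-1-en-1-yl)-2-oxooxolan-3-yl]propyl methanesulfonate (diastereomer mixture) | COc1cc(C)cc2O[C@](C)(CCC(OS(C)(=O)=O)C3C[C@H](C=C(C)C)OC3=O)CCc12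
F11 | step 13 | methyl (1S,2R)-2-{2-[(2R)-5-methoxy-2,7-dimethyl-4-oxo-3,4-dihydro-2H-chromen-2-yl]ethyl}-3,3-dimethylcyclohexane-1-carboxylate | COc1cc(C)cc2O[C@](C)(CC[C@@H]3[C@@H](C(=O)OC)CCCC3(C)C)CC(=O)c12
F12 | step 13 | methyl (1S,2R)-2-{2-[(2R)-4-hydroxy-5-methoxy-2,7-dimethyl-3,4-dihydro-2H-chromen-2-yl]ethyl}-3,3-dimethylcyclohexane-1-carboxylate (both C-4 epimers) | COc1cc(C)cc2O[C@](C)(CC[C@@H]3[C@@H](C(=O)OC)CCCC3(C)C)CC(O)c12
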